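Slowness can still win a flask. In Saturday's run J starts behind, 1.7% of the E charged against 6.8% of Z, yet at 5.00 min it stands at 7.9% against 1.2%.

| setting | Saturday's | Tuesday's | flask |
|---|---|---|---|
| E | 1.5 M | 1.5 M | 1.5 M |
| Q | 1.5 M | 2.2 M | 3.00 M |
| remark | run made earlier | run made earlier |  |
| time |  |  | 6.0 min |

- Saturday's (time / min: J / %, Z / %): 0.417: 1.7, 6.8; 0.667: 3.0, 8.1; 1.00: 3.1, 7.6; 2.00: 6.2, 5.4; 3.00: 7.4, 3.7; 5.00: 7.9, 1.2
- Tuesday's (time / min: J / %, Z / %): 0.333: 1.8, 8.0; 1.00: 4.9, 10.1; 1.50: 7.1, 8.5; 2.50: 9.4, 5.7; 4.00: 9.9, 2.3; 5.00: 10.5, 2.9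

(readings scatter by 0.5 percentage points)

1. share of J in J plus Z at 2.0 s
2. share of J in J plus Z at 6.0 min
3. which of J and Z there is more of at 6.0 min

You can clear this up by counting half-lives. Z, the kinetic product, falls after its peak while J does not fall in these readings. From Tuesday's run, the tail half-life, the time in which Z's fraction of the charge halves past its peak, reads 1.41 min; Saturday's reads 1.38 min.

My own reckoning scales Tuesday's peak Z and last J by the Q charged:

Half-lives from Tuesday's peak reading to the asked time: 3.56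

Z: 13.8% falls to 1.17%

J: 14.3%

Share of J: 92.4%

The forecast, made separately, gave 13% early and 91% late, with J ahead, its J being one that “plateaus as Q disappears”.

The flask gives 16.6% and 87.7%, with J ahead, 12.9% against 1.82%.

    E + Z → X (k = 0.00129 L mol⁻¹ s⁻¹)
    E + Q ⇌ Z (K = 0.380 L mol⁻¹, k = 0.00315 L mol⁻¹ s⁻¹)
    Q → D (k = 0.00170 s⁻¹)
    Z → L (k = 0.0267 s⁻¹)
    E + Q ⇌ J (K = 0.710 L mol⁻¹, k = 6.06 × 10⁻⁴ L mol⁻¹ s⁻¹)

Z's half-life through Z → L is 0.433 min, and J's for going back is 14 min. So the asked time is 13.9 half-lives of that loss for Z but 0.443 of one for J. The tail count gave 1.17% of Z, and the flask holds 1.82%, with Z still made at 0.825 of the rate it is used up.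

The reckoning scales by Q and takes no account of E, so in the neighbour flask with 2.5 M of E the same 3.56 half-lives again give 1.17% of Z and a share of 92.4%. Computed, it holds 1.47% of Z, and the share is 88.6%.

The runs are calculated for an exercise; the scatter is artificial.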